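The numbers stand for no real mixture.

The meeting took up one question: how much target, solid product included, this flask holds at 15 min, and whether any change adds more than the margin.

    solid substrate ⇌ dissolved substrate, rate k1*(cs1 - [dissolved substrate]) while solid is left; crystals form when [dissolved substrate] > cs1 (cs1 = 44 mM, k1 = 0.0029 s⁻¹)
    dissolved substrate + partner ⇌ target (K2 = 5.3 M⁻¹, k2 = 0.40 M⁻¹ s⁻¹)
    dissolved substrate + target → side product (k3 = 0.27 M⁻¹ s⁻¹)
    solid product ⇌ target, rate k4*(cs4 - [target]) while solid is left; crystals form when [target] > cs4 (cs4 = 42 mM, k4 = 0.57 s⁻¹)
    2 partner → self-condensation product (k5 = 0.0070 M⁻¹ s⁻¹)
    partner ⇌ dormant form (K6 = 21, k6 = 4.7 × 10⁻⁴ s⁻¹)

solid substrate 0.10 M; partner 0.150 M; time 15 min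

- north: doubling the amount of partner, all else as stated
- south: doubling the solubility in step 4, all else as stated
- north-east: doubling the dissolution coefficient of step 1, all else as stated
- south-west: doubling the dissolution coefficient of step 4, all else as stated

- a species is counted by the solid substrate in it: one side product counts as two
- amounts and yields of target count solid product too
- for a step with 2 of a species take k times the square, and two of it per event
- given per volume of solution although it is solid: solid substrate, solid product
- at the start none of the solid substrate is in solution
- run time (flask): 15 min

- how much target and solid product together there is at 15 min, in percent of the solid substrate charged
- the change that raises the amount of target and solid product together at 15 min, in percent of the solid substrate charged most ("none" if none brings more than 2 percentage points) (north / south / north-east / south-west / none)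
- amount of target and solid product together at 15 min, in percent of the solid substrate charged, after south-west

Minutes. I opened by arguing that the joining of dissolved substrate and partner is fast, the half-life of dissolved substrate by this forward step alone, with partner as charged, being 0.19 min and far shorter than the run, so I took the step as a pre-equilibrium and reckoned with what it leaves free. Target over dissolved substrate then equals the equilibrium constant of that step times the free partner, 0.795 at the charge; I named this the holding ratio.

I argued next that a saturated solution at that ratio carries 35.0 mM of target, less than the solubility of 42 mM, so I expected no crystals. Free partner falls, with a first half-life of 7.94 min by self-condensation and, counting the forward rate alone, 25 min towards the dormant form. Multiplying the two decays as though separate, I put 22.7% of it free at the end. The ratio is then 0.180, which for a saturated solution means 7.93% of the charge as target. My reckoning stopped there, since I could not say by hand how full the solution stands.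

The forecast was then read: 3.5%, best change none, and 3.5% after south-west, with this ground for the changes to step 4: “No solid product ever forms, so the two step 4 changes do nothing”. I noted that its yield is lower than my figure for a saturated solution.

The flask gives 3.51%, best change none, and 3.51% after south-west. The undoing of target into dissolved substrate and partner holds this yield down: with that undoing struck out, the flask gives 31.7% instead of 3.51%. At the end of the flask, 19% of the partner is free, so the holding ratio is 0.151, and on 25.1% of dissolved substrate that makes 3.79% of target against 3.51% read. In the neighbour charged with 0.060 M of partner, 25% of its charge is left, the ratio is 0.0782, and 29.4% of dissolved substrate makes 2.30%, where that flask reads 2.12%.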